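The C3/C4 cis-diol of ring A is read as a C3=C4 alkene, which is the retron of a [4+2] cycloaddition between a C2=C3–C4=C5 diene and a C1=C10 dienophile. C14 is carried as a formyl group on C10, so the dienophile is a 2-substituted acrolein. An enantioselective intramolecular Diels–Alder reaction of an achiral (E)-triene enal, in which C6–C9 link C5 to C10 and C8 is masked as a 1,3-dithiane, forms C1–C2 and C5–C10, closes ring A and ring B and sets C5 and C10 in one operation. The C8 ketone later admits C11–C13 and the enone.

Key step: step 8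

Remarks on the chemistry (assumptions):
- Numbering is that of eudesmane: ring A = C1–C5 and C10, ring B = C5–C10, C14 on C10, C15 on C4, C11–C13 on C7; β is the face of C14.
- The masked C8 carbonyl passes through the cycloaddition as the 1,3-dithiane used to assemble the chain, because an O,O-ketal could ionise or bind the boron cation; this changes a spectator group only.
- The sense of induction in step 8 is assigned from the accepted transition-state model for 2-substituted acroleins and is to be confirmed on the first run.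
- The cycloadduct is (5S,10S) and the later intermediates are (5R,10R): only the descriptors change when formyl becomes methyl.

Step 1
Reactants: 1 1,3-dithiane; 2 2-(2-bromoethyl)-1,3-dioxolane
Product: 4 2-[2-(1,3-dioxolan-2-yl)ethyl]-1,3-dithiane, via 2-lithio-1,3-dithiane 3 (not isolated)
Conditions: n-BuLi, THF, −30 °C; then 2, −78 °C → rt
Reagents that add atoms: none
Why: Corey–Seebach alkylation, in which the sulfur-stabilised carbanion displaces a primary bromide bearing a base-stable acetal, installs C8 with C7, C6 and C5 (at the aldehyde level) and avoids alkylation with an elimination-prone dienyl halide.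

Step 2
Reactants: 4 2-[2-(1,3-dioxolan-2-yl)ethyl]-1,3-dithiane; 5 ethyl 2-(bromomethyl)prop-2-enoate
Product: 7 ethyl 2-({2-[2-(1,3-dioxolan-2-yl)ethyl]-1,3-dithian-2-yl}methyl)prop-2-enoate, via lithiated dithiane 6 (not isolated)
Conditions: n-BuLi, THF, −20 °C, 3 h; then 5, −78 °C
Reagents that add atoms: none
Why: second Corey–Seebach alkylation, in which direct and allylic (SN2′) attack on the bromomethyl acrylate give the same product, brings in C9, C10, C1 and C14 while C8 is never a free ketone beside the acrylate.

Step 3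
Reactants: 7 ethyl 2-({2-[2-(1,3-dioxolan-2-yl)ethyl]-1,3-dithian-2-yl}methyl)prop-2-enoate
Product: 8 ethyl 2-{[2-(3-oxopropyl)-1,3-dithian-2-yl]methyl}prop-2-enoate
Conditions: 1 M HCl (aq), THF, rt
Reagents that add atoms: water, O
Why: acetal hydrolysis frees the C5 aldehyde selectively because a thioacetal is inert to dilute aqueous acid and the acrylate ester is not touched.

Step 4
Reactants: 8 ethyl 2-{[2-(3-oxopropyl)-1,3-dithian-2-yl]methyl}prop-2-enoate; 9 2-(triphenylphosphoranylidene)propanal
Product: 10 ethyl 2-({2-[(3E)-4-methyl-5-oxopent-3-en-1-yl]-1,3-dithian-2-yl}methyl)prop-2-enoate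
Conditions: toluene, 80 °C
Reagents that add atoms: none
Why: Wittig olefination with a formyl-stabilised ylide should give the (E)-2-methyl enal, which fixes the C4=C5 geometry and brings in C15, and the aliphatic aldehyde reacts far faster than the product enal or the ester.

Step 5
Reactants: 10 ethyl 2-({2-[(3E)-4-methyl-5-oxopent-3-en-1-yl]-1,3-dithian-2-yl}methyl)prop-2-enoate
Product: 11 ethyl 2-({2-[(3E)-4-methylhexa-3,5-dien-1-yl]-1,3-dithian-2-yl}methyl)prop-2-enoate
Conditions: Ph3PCH3Br, KN(SiMe3)2, THF, 0 °C; then 10, −78 → 0 °C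
Reagents that add atoms: methyltriphenylphosphonium bromide, C[P+](c1ccccc1)(c1ccccc1)c1ccccc1.[Br-]
Why: Wittig methylenation of the enal adds C2 at low temperature without touching the C4=C5 geometry, and with no excess of ylide it should outpace conjugate addition to the acrylate.

Step 6
Reactants: 11 ethyl 2-({2-[(3E)-4-methylhexa-3,5-dien-1-yl]-1,3-dithian-2-yl}methyl)prop-2-enoate
Product: 12 2-({2-[(3E)-4-methylhexa-3,5-dien-1-yl]-1,3-dithian-2-yl}methyl)prop-2-en-1-ol
Conditions: i-Bu2AlH (2.2 equiv), CH2Cl2, −78 °C; aq. potassium sodium tartrate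
Reagents that add atoms: none
Why: hydride reduction of the conjugated ester by 1,2-delivery gives the allylic alcohol and leaves the diene and the dithiane alone.

Step 7
Reactants: 12 2-({2-[(3E)-4-methylhexa-3,5-dien-1-yl]-1,3-dithian-2-yl}methyl)prop-2-en-1-ol
Product: 13 2-({2-[(3E)-4-methylhexa-3,5-dien-1-yl]-1,3-dithian-2-yl}methyl)prop-2-enal
Conditions: MnO2 (activated, excess), CH2Cl2, rt; filtered, kept cold and used at once
Reagents that add atoms: none
Why: allylic oxidation with MnO2 is neutral and stops at the aldehyde, so neither the sulfur atoms nor the diene are oxidised and the 2-substituted acrolein is not isomerised.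

Step 8
Reactants: 13 2-({2-[(3E)-4-methylhexa-3,5-dien-1-yl]-1,3-dithian-2-yl}methyl)prop-2-enal
Product: 14 (4aS,8aS)-5-methyl-3,4,4a,7,8,8a-hexahydro-1H-spiro[naphthalene-2,2′-[1,3]dithiane]-8a-carbaldehyde
Conditions: (R)-3,3-diphenyl-1-(o-tolyl)tetrahydro-1H,3H-pyrrolo[1,2-c][1,3,2]oxazaborole (20 mol%), HN(SO2CF3)2 (17 mol%), CH2Cl2, −78 → −40 °C
Reagents that add atoms: none
Why: The N-protonated oxazaborolidine binds the formyl oxygen, with the formyl hydrogen held against the ring oxygen, and so lowers the LUMO of the C1=C10 bond, after which the s-cis C2=C3–C4=C5 diene adds in a concerted, asynchronous [4+2] cycloaddition in which C1–C2 bonding runs ahead of C5–C10 bonding; the closest known reaction types are the cationic oxazaborolidine-catalysed Diels–Alder reaction of 2-substituted acroleins and Lewis acid-promoted intramolecular cycloadditions of 1,7,9-decatrienes. Ring A (C1, C2, C3, C4, C5, C10) is closed by the cycloaddition itself as a cyclohexene with its double bond at C3=C4, and ring B (C5–C10) is closed in the same event because the four-carbon tether C6–C9 spans the two carbons of the new C5–C10 bond in a chair-like array. C10 is set by the catalyst: in the accepted model the (S)-catalyst stacks the bound s-trans enal on a phenyl group and leaves open the face from which tether, formyl and methylene run clockwise, and since 14 needs the other face the (R)-catalyst is used, which should give the (10S)-aldehyde with the formyl group β. C5 is set relative to C10 by the formyl-endo, tether-exo transition state together with the (E)-geometry of C4=C5, which places C6 outside the diene and H5 anti to the formyl group, the trans ring fusion. The step needs enantiofacial selection at C10 and endo orientation of the formyl group; the first comes from the catalyst, the second from the Lewis acid-bound carbonyl lying under the diene while the tether reaches C10 as a strain-free chair. The dithiane at C8 favours the reactive rotamer through its geminal substituents, cannot ionise as an O,O-ketal could, and offers only soft donor atoms to the hard boron cation.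

Step 9
Reactants: 14 (4aS,8aS)-5-methyl-3,4,4a,7,8,8a-hexahydro-1H-spiro[naphthalene-2,2′-[1,3]dithiane]-8a-carbaldehyde
Product: 16 (4aR,8aR)-5,8a-dimethyl-3,4,4a,7,8,8a-hexahydro-1H-spiro[naphthalene-2,2′-[1,3]dithiane], via N-silyl hydrazone 15 (not isolated)
Conditions: 1,2-bis(tert-butyldimethylsilyl)hydrazine, Sc(OSO2CF3)3 (0.01 mol%), neat, rt; then KOt-Bu, t-BuOH, DMSO, 23 °C
Reagents that add atoms: none
Why: Wolff–Kishner reduction in its room-temperature N-silylhydrazone form turns the formyl group into the C14 methyl group by loss of N2, is chosen because hot hydrazine and alkali could also reduce the thioacetal, and cannot disturb the quaternary C10 or the non-enolisable C5.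

Step 10
Reactants: 16 (4aR,8aR)-5,8a-dimethyl-3,4,4a,7,8,8a-hexahydro-1H-spiro[naphthalene-2,2′-[1,3]dithiane]
Product: 17 (4aR,8aR)-5,8a-dimethyl-3,4,4a,7,8,8a-hexahydronaphthalen-2(1H)-one
Conditions: MeI, CaCO3, MeCN/H2O (4:1), 50 °C
Reagents that add atoms: water, O
Why: alkylative hydrolysis of the thioacetal (S-methylation, capture of the thionium ion by water) releases the C8 ketone under buffered conditions that should neither move the C3=C4 bond nor epimerise a centre.

Step 11
Reactants: 17 (4aR,8aR)-5,8a-dimethyl-3,4,4a,7,8,8a-hexahydronaphthalen-2(1H)-one; 18 acetone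
Product: 21 (5R,7R,10R)-11-hydroxyeudesm-3-en-8-one, via lithium enolate 19 (not isolated), via chlorozinc enolate 20 (not isolated)
Conditions: LiN(i-Pr)2, THF, −78 °C; ZnCl2; acetone, −78 → −40 °C; aq. NH4Cl
Reagents that add atoms: none
Why: directed aldol addition, in which kinetic deprotonation occurs at C7 and not at C9 (neopentyl to the quaternary C10) and the zinc aldolate chelate holds back the retro-aldol reaction, adds C11–C13; the C7 centre, expected mainly as the equatorial 7β epimer shown, is removed in the next step.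

Step 12
Reactants: 21 (5R,7R,10R)-11-hydroxyeudesm-3-en-8-one
Product: 23 (5R,10R)-eudesma-3,7(11)-dien-8-one, via tertiary mesylate 22 (not isolated)
Conditions: MsCl, Et3N, 4-(dimethylamino)pyridine (cat.), CH2Cl2, 0 °C → rt; then 1,8-diazabicyclo[5.4.0]undec-7-ene (DBU), rt
Reagents that add atoms: none
Why: E1cB dehydration through the mesylate removes the acidic H7 and gives the conjugated C7=C11 enone, and DBU should bring any isopropenyl isomer into conjugation.

Step 13
Reactants: 23 (5R,10R)-eudesma-3,7(11)-dien-8-one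
Product: 24 (3R,4S,5R,10R)-3α,4α-dihydroxyeudesm-7(11)-en-8-one
Conditions: OsO4 (2 mol%), N-methylmorpholine N-oxide, acetone/H2O (10:1), 0 °C → rt
Reagents that add atoms: N-methylmorpholine N-oxide, C[N+]1([O-])CCOCC1; water, O; osmium tetroxide (oxygen carrier), O=[Os](=O)(=O)=O
Why: OsO4-catalysed syn-dihydroxylation takes the electron-rich C3=C4 bond and not the tetrasubstituted enone, and approaches from the α face because the axial C14 methyl group shields the β face of ring A, which sets C3 (R) and C4 (S) as the 3α,4α-diol.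

Step 14
Reactants: 24 (3R,4S,5R,10R)-3α,4α-dihydroxyeudesm-7(11)-en-8-one
Product: 26 (3R,4S,5R,10R)-3α,4α,11-trihydroxyeudesm-6-en-8-one, via C11 hydroperoxide 25 (not isolated)
Conditions: O2, hν (visible), 5,10,15,20-tetraphenylporphyrin (1 mol%), CH2Cl2, 0 °C; then PPh3
Reagents that add atoms: dioxygen, O=O
Why: Schenck ene reaction of singlet oxygen with the s-cis enone follows the geminal rule for α,β-unsaturated carbonyl compounds, so that oxygen bonds to the β-carbon C11, hydrogen leaves C6 and the double bond moves to C6=C7 in conjugation, after which PPh3 reduces the hydroperoxide; the resulting s-trans enone is inert to singlet oxygen.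

Step 15
Reactants: 26 (3R,4S,5R,10R)-3α,4α,11-trihydroxyeudesm-6-en-8-one; 27 angelic acid
Product: 29 (3R,4S,5R,10R)-3α-[(Z)-2-methylbut-2-enoyloxy]-4α,11-dihydroxyeudesm-6-en-8-one, via mixed anhydride 28 (not isolated)
Conditions: 27, 2,4,6-trichlorobenzoyl chloride, Et3N, toluene, rt; then 26, 80 °C
Reagents that add atoms: none
Why: Yamaguchi-type acylation through the mixed anhydride, run without a nucleophilic amine catalyst, should transfer the (Z)-acyl group without Z to E isomerisation, and only the secondary C3 hydroxyl reacts because the C4 and C11 hydroxyls are tertiary.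

Compound list

1 | 1,3-dithiane | C1CSCSC1 | starting material
2 | 2-(2-bromoethyl)-1,3-dioxolane | BrCCC1OCCO1 | starting material
3 | 2-lithio-1,3-dithiane (not isolated) | [Li]C1SCCCS1 | intermediate
4 | 2-[2-(1,3-dioxolan-2-yl)ethyl]-1,3-dithiane | C1CSC(CCC2OCCO2)SC1 | intermediate
5 | ethyl 2-(bromomethyl)prop-2-enoate | C=C(CBr)C(=O)OCC | starting material
6 | 2-lithio-2-[2-(1,3-dioxolan-2-yl)ethyl]-1,3-dithiane (not isolated) | [Li]C1(CCC2OCCO2)SCCCS1 | intermediate
7 | ethyl 2-({2-[2-(1,3-dioxolan-2-yl)ethyl]-1,3-dithian-2-yl}methyl)prop-2-enoate | C=C(CC1(CCC2OCCO2)SCCCS1)C(=O)OCC | intermediate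
8 | ethyl 2-{[2-(3-oxopropyl)-1,3-dithian-2-yl]methyl}prop-2-enoate | C=C(CC1(CCC=O)SCCCS1)C(=O)OCC | intermediate
9 | 2-(triphenylphosphoranylidene)propanal | CC(C=O)=P(c1ccccc1)(c1ccccc1)c1ccccc1 | starting material
10 | ethyl 2-({2-[(3E)-4-methyl-5-oxopent-3-en-1-yl]-1,3-dithian-2-yl}methyl)prop-2-enoate | C=C(CC1(CC/C=C(\C)C=O)SCCCS1)C(=O)OCC | intermediate
11 | ethyl 2-({2-[(3E)-4-methylhexa-3,5-dien-1-yl]-1,3-dithian-2-yl}methyl)prop-2-enoate | C=C(CC1(CC/C=C(\C)C=C)SCCCS1)C(=O)OCC | intermediate
12 | 2-({2-[(3E)-4-methylhexa-3,5-dien-1-yl]-1,3-dithian-2-yl}methyl)prop-2-en-1-ol | C=C(CO)CC1(CC/C=C(\C)C=C)SCCCS1 | intermediate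
13 | 2-({2-[(3E)-4-methylhexa-3,5-dien-1-yl]-1,3-dithian-2-yl}methyl)prop-2-enal; achiral (E)-triene enal with C8 as 1,3-dithiane | C=C(C=O)CC1(CC/C=C(\C)C=C)SCCCS1 | intermediate
14 | (4aS,8aS)-5-methyl-3,4,4a,7,8,8a-hexahydro-1H-spiro[naphthalene-2,2′-[1,3]dithiane]-8a-carbaldehyde; trans-fused, 10β-formyl, H5 α, C3=C4, C8 dithiane | O=C[C@]12CCC=C(C)[C@@H]1CCC1(C2)SCCCS1 | intermediate
15 | (E)-N-(tert-butyldimethylsilyl)hydrazone of 14 (not isolated) | CC(C)(C)[Si](C)(C)N/N=C/[C@]12CCC=C(C)[C@@H]1CCC1(C2)SCCCS1 | intermediate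
16 | (4aR,8aR)-5,8a-dimethyl-3,4,4a,7,8,8a-hexahydro-1H-spiro[naphthalene-2,2′-[1,3]dithiane]; C14 methyl β, H5 α | C[C@]12CCC=C(C)[C@@H]1CCC1(C2)SCCCS1 | intermediate
17 | (4aR,8aR)-5,8a-dimethyl-3,4,4a,7,8,8a-hexahydronaphthalen-2(1H)-one; 11,12,13-trinoreudesm-3-en-8-one | C[C@]12CCC=C(C)[C@@H]1CCC(=O)C2 | intermediate
18 | acetone | CC(C)=O | starting material
19 | lithium C7 enolate of 17 (not isolated) | C[C@]12CCC=C(C)[C@@H]1CC=C(O[Li])C2 | intermediate
20 | chlorozinc C7 enolate of 17 (not isolated) | C[C@]12CCC=C(C)[C@@H]1CC=C(O[Zn]Cl)C2 | intermediate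
21 | (5R,7R,10R)-11-hydroxyeudesm-3-en-8-one; 7β side chain | C[C@]12CCC=C(C)[C@@H]1C[C@H](C(C)(C)O)C(=O)C2 | intermediate
22 | C11 methanesulfonate of 21 (not isolated) | C[C@]12CCC=C(C)[C@@H]1C[C@H](C(C)(C)OS(C)(=O)=O)C(=O)C2 | intermediate
23 | (5R,10R)-eudesma-3,7(11)-dien-8-one | C[C@]12CCC=C(C)[C@@H]1CC(=C(C)C)C(=O)C2 | intermediate
24 | (3R,4S,5R,10R)-3α,4α-dihydroxyeudesm-7(11)-en-8-one | O[C@@H]1CC[C@]2(C)CC(=O)C(=C(C)C)C[C@H]2[C@]1(C)O | intermediate
25 | (3R,4S,5R,10R)-11-hydroperoxy-3α,4α-dihydroxyeudesm-6-en-8-one (not isolated) | O[C@@H]1CC[C@]2(C)CC(=O)C(C(C)(C)OO)=C[C@H]2[C@]1(C)O | intermediate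
26 | (3R,4S,5R,10R)-3α,4α,11-trihydroxyeudesm-6-en-8-one | O[C@@H]1CC[C@]2(C)CC(=O)C(C(C)(C)O)=C[C@H]2[C@]1(C)O | intermediate
27 | angelic acid; (Z)-2-methylbut-2-enoic acid | C/C=C(/C)C(=O)O | starting material
28 | (Z)-2-methylbut-2-enoic 2,4,6-trichlorobenzoic anhydride (not isolated) | C/C=C(/C)C(=O)OC(=O)c1c(Cl)cc(Cl)cc1Cl | intermediate
29 | (3R,4S,5R,10R)-3α-[(Z)-2-methylbut-2-enoyloxy]-4α,11-dihydroxyeudesm-6-en-8-one | C/C=C(/C)C(=O)O[C@@H]1CC[C@]2(C)CC(=O)C(C(C)(C)O)=C[C@H]2[C@]1(C)O | target

Total step count: 15. Longest linear sequence: 15 steps (1 to 29).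

Steps most likely to fail

Step 8. The boron cation may be held by the sulfur atoms, may discriminate poorly between the two faces of the α-tethered acrolein, or the formyl-exo pathway may compete, so that the adduct forms slowly, in low enantiomeric purity or as a cis/trans mixture. The fallback sets out from 13 and replaces catalyst control by resolution. Cycloaddition with the achiral Lewis acid Me2AlCl (CH2Cl2, −78 °C) should give the racemic trans adduct F1, from which any cis isomer is removed by chromatography. Condensation with (1R,2R)-N,N′-dimethyl-1,2-diphenylethane-1,2-diamine (Et2O, molecular sieves, rt) gives the imidazolidine of the (5S,10S)-aldehyde F2 and the diastereomeric imidazolidine of its enantiomer F3, which are separated by chromatography. Hydrolysis of F2 (dilute aq. HCl, Et2O, 0 °C) returns the route at 14.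

Step 14. Hydrogen abstraction from the C12/C13 methyl groups instead of C6 would place the oxygen on C7 and deconjugate the alkene. The fallback sets out from 21 and avoids the ene reaction. Direct dehydrogenation of the β-hydroxy ketone with 2-iodoxybenzoic acid (DMSO, 65 °C) can only introduce C6=C7, because C10 bears no hydrogen, and the tertiary alcohol is inert; it should give (5R,10R)-11-hydroxyeudesma-3,6-dien-8-one F4. Dihydroxylation of F4 with OsO4 and N-methylmorpholine N-oxide, as in step 13, should take the isolated C3=C4 bond from the α face and returns the route at 26.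

Step 15. Z to E isomerisation of the activated acyl unit, or slow acylation of the axial C3 hydroxyl next to the quaternary C4, may erode the ester geometry or the conversion. The fallback sets out from 26 and builds the Z-alkene on the molecule. Esterification with 2-[bis(2,2,2-trifluoroethoxy)phosphoryl]propanoic acid (N,N′-dicyclohexylcarbodiimide, 4-(dimethylamino)pyridine, CH2Cl2) should give the C3 phosphonopropanoate F5, as both epimers at the phosphonate carbon. Still–Gennari olefination of F5 with acetaldehyde (KN(SiMe3)2, 18-crown-6, THF, −78 °C) should give the (Z)-2-methylbut-2-enoate and returns the route at 29.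

Further compounds

F1 | step 8 | racemic trans adduct (14 and its enantiomer) | O=C[C@]12CCC=C(C)[C@@H]1CCC1(C2)SCCCS1.O=C[C@@]12CCC=C(C)[C@H]1CCC1(C2)SCCCS1
F2 | step 8 | (4R,5R)-1,3-dimethyl-4,5-diphenylimidazolidine formed at the formyl carbon of 14 | CN1[C@H](c2ccccc2)[C@@H](c2ccccc2)N(C)C1[C@]12CCC=C(C)[C@@H]1CCC1(C2)SCCCS1
F3 | step 8 | (4R,5R)-1,3-dimethyl-4,5-diphenylimidazolidine formed at the formyl carbon of the enantiomer of 14 | CN1[C@H](c2ccccc2)[C@@H](c2ccccc2)N(C)C1[C@@]12CCC=C(C)[C@H]1CCC1(C2)SCCCS1
F4 | step 14 | (5R,10R)-11-hydroxyeudesma-3,6-dien-8-one | C[C@]12CCC=C(C)[C@@H]1C=C(C(C)(C)O)C(=O)C2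
F5 | step 15 | C3 2-[bis(2,2,2-trifluoroethoxy)phosphoryl]propanoate of 26 | CC(C(=O)O[C@@H]1CC[C@]2(C)CC(=O)C(C(C)(C)O)=C[C@H]2[C@]1(C)O)P(=O)(OCC(F)(F)F)OCC(F)(F)F
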